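**Strategy.** Everything rests on cutting the C2–aryl bond of the 3,7-dioxabicyclo[3.3.0]octane core. C2 sits between O3 and the carbinol carbon C1 of ring A (C1–C2–O3–C4–C5), so it is an acetal-level carbon that can be unmasked as an oxocarbenium ion and arylated by plain veratrole. In one acid-catalysed operation a monocyclic lactol tetraol closes ring B (C1–C5–C6–O7–C8) through the C6 benzylic cation and undergoes exo-selective Friedel–Crafts arylation at C2, setting C6 and C2 on the convex face. The precursor, with C1 and C5 already set, comes in four steps from tulipalin A and veratraldehyde.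

Key step: step 5

Remark: the atom labels C1–C8 of the final bicycle (C1 carbinol, C2, O3, C4, C5, C6, O7, C8) are used for the corresponding atoms of every intermediate.

Assumption: the ligand antipode in step 2 is the one that gives Si-face attack on the aldehyde; the mirror-image ligand is used if the sense proves opposite.

Assumption: isogmelinol is taken to be the di-exo isomer, both aryl groups on the convex face and the C2 aryl cis to the C1 hydroxyl, which is what the target SMILES encodes.

**Step 1**
Reactants: 1 α-methylene-γ-butyrolactone (tulipalin A)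
Product: 3 3-(bromomethyl)furan-2(5H)-one, via dibromide 2 (not isolated)
Conditions: Br2, CH2Cl2, 0 °C to rt; then i-Pr2NEt, 0 °C to rt
Reagents that add atoms: bromine BrBr
Why: Bromine adds to the exocyclic alkene and E2 loss of HBr towards the ring CH2 gives the conjugated butenolide carrying an allylic bromide (bromination–dehydrobromination); no stereocentre is involved.

**Step 2**
Reactants: 3 3-(bromomethyl)furan-2(5H)-one; 4 3,4-dimethoxybenzaldehyde (veratraldehyde)
Product: 6 (R)-4-[(S)-(3,4-dimethoxyphenyl)(hydroxy)methyl]-3-methylenedihydrofuran-2(3H)-one, via silyl ether 5 (not isolated)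
Conditions: CrCl2 (10 mol %), chiral tridentate 1,8-bis[(S)-4-isopropyloxazolin-2-yl]carbazole ligand (12 mol %), i-Pr2NEt (30 mol %), Mn powder, TMSCl, THF, 0 °C to rt; then 10% aq citric acid; chromatographic removal of the minor diastereomer
Reagents that add atoms: none
Why: Chromium-catalysed asymmetric Nozaki–Hiyama–Kishi allylation: the ring-locked allylchromium reacts at its γ-carbon (C5) through a closed six-membered chair transition state, which sets C5 anti to the C6 carbinol, while the ligand directs Si-face attack on the aldehyde; C5 alone carries the absolute configuration forward, so the minor diastereomer is removed here.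

**Step 3**
Reactants: 6 (R)-4-[(S)-(3,4-dimethoxyphenyl)(hydroxy)methyl]-3-methylenedihydrofuran-2(3H)-one
Product: 7 (3S,4R)-4-[(S)-(3,4-dimethoxyphenyl)(hydroxy)methyl]-3-hydroxy-3-(hydroxymethyl)dihydrofuran-2(3H)-one
Conditions: OsO4 (2 mol %), NMO, acetone–H2O (4:1), rt
Reagents that add atoms: osmium tetroxide O=[Os](=O)(=O)=O (catalytic oxygen carrier); N-methylmorpholine N-oxide C[N+]1([O-])CCOCC1; water O
Why: Catalytic OsO4 syn-dihydroxylation of the 1,1-disubstituted alkene should occur on the face anti to the bulky C5 substituent, so the C1 hydroxyl ends trans and the new C8 hydroxymethyl cis to the C6 arm, the arrangement ring B needs.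

**Step 4**
Reactants: 7 (3S,4R)-4-[(S)-(3,4-dimethoxyphenyl)(hydroxy)methyl]-3-hydroxy-3-(hydroxymethyl)dihydrofuran-2(3H)-one
Product: 8 (3S,4R)-4-[(S)-(3,4-dimethoxyphenyl)(hydroxy)methyl]-3-(hydroxymethyl)tetrahydrofuran-2,3-diol (lactol, both C2 anomers)
Conditions: i-Bu2AlH (DIBAL-H, 5 equiv), THF, −78 °C; MeOH, aq potassium sodium tartrate
Reagents that add atoms: none
Why: Partial lactone reduction with DIBAL-H should stop at the aluminium hemiacetal at low temperature and give the lactol on work-up, as is routine for α-hydroxy lactones; no stereocentre is touched, and any translactonised isomer gives the same hydroxy aldehyde.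

**Step 5**
Reactants: 8 lactol tetraol (both C2 anomers); 9 1,2-dimethoxybenzene (veratrole)
Product: 12 isogmelinol (1S,2R,5R,6S)-2,6-bis(3,4-dimethoxyphenyl)-3,7-dioxabicyclo[3.3.0]octan-1-ol, via bicyclic lactol 10 (not isolated), via oxocarbenium ion 11 (not isolated)
Conditions: veratrole (10 equiv), Sc(OTf)3 (10 mol %), HFIP–CH2Cl2 (1:4), 0 °C to rt
Reagents that add atoms: none
Why: The acid ionises the benzylic C6–OH to a quinoid 3,4-dimethoxybenzyl cation that the C8 hydroxyl captures (5-exo-trig closure of ring B, cis-fused by necessity because C1 and C5 are already set), giving bicyclic lactol 10. Loss of water from C2 then gives oxocarbenium ion 11, which veratrole attacks through the position para to one methoxy group, followed by rearomatisation. The closest known reaction types are the acid-mediated cyclodehydration of 1-aryl-1,4-diols used to close furofuran rings and the dehydrative Friedel–Crafts C-arylation of lactols and glycosyl donors with alkoxyarenes. C6 is set by reversible benzylic ionisation, which should settle the aryl group on the exo (convex) face whatever the carbinol configuration of 8. C2 is set by attack on the convex face of the cis-fused bicycle, the face that carries only the small C1 hydroxyl, so the new aryl ends exo and cis to that hydroxyl, and the same isomer is favoured if the C2–O3 bond re-ionises. The step needs arylation at C2 and not at C6: the C6 cation is trapped by the internal C8 hydroxyl far faster than by external veratrole, cation 11 has no productive internal nucleophile, and excess veratrole outcompetes the electron-rich rings of substrate and product.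

**Compound list**
1 | α-methylene-γ-butyrolactone (3-methylenedihydrofuran-2(3H)-one, tulipalin A) | C=C1CCOC1=O | starting material
2 | 3-bromo-3-(bromomethyl)dihydrofuran-2(3H)-one (racemic) | BrCC1(Br)CCOC1=O | intermediate
3 | 3-(bromomethyl)furan-2(5H)-one | BrCC1=CCOC1=O | intermediate
4 | 3,4-dimethoxybenzaldehyde (veratraldehyde) | COc1ccc(C=O)cc1OC | starting material
5 | (R)-4-[(S)-(3,4-dimethoxyphenyl)(trimethylsilyloxy)methyl]-3-methylenedihydrofuran-2(3H)-one | C=C1C(=O)OC[C@@H]1[C@H](O[Si](C)(C)C)c1ccc(OC)c(OC)c1 | intermediate
6 | (R)-4-[(S)-(3,4-dimethoxyphenyl)(hydroxy)methyl]-3-methylenedihydrofuran-2(3H)-one | C=C1C(=O)OC[C@@H]1[C@H](O)c1ccc(OC)c(OC)c1 | intermediate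
7 | (3S,4R)-4-[(S)-(3,4-dimethoxyphenyl)(hydroxy)methyl]-3-hydroxy-3-(hydroxymethyl)dihydrofuran-2(3H)-one | OC[C@]1(O)C(=O)OC[C@@H]1[C@H](O)c1ccc(OC)c(OC)c1 | intermediate
8 | (3S,4R)-4-[(S)-(3,4-dimethoxyphenyl)(hydroxy)methyl]-3-(hydroxymethyl)tetrahydrofuran-2,3-diol (both C2 anomers) | OC[C@]1(O)C(O)OC[C@@H]1[C@H](O)c1ccc(OC)c(OC)c1 | intermediate
9 | 1,2-dimethoxybenzene (veratrole) | COc1ccccc1OC | starting material
10 | (1S,5R,6S)-6-(3,4-dimethoxyphenyl)-3,7-dioxabicyclo[3.3.0]octane-1,2-diol (both C2 anomers) | COc1ccc([C@H]2OC[C@]3(O)C(O)OC[C@H]23)cc1OC | intermediate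
11 | C2=O3 oxocarbenium ion derived from 10 | COc1ccc([C@H]2OC[C@]3(O)C=[O+]C[C@H]23)cc1OC | intermediate
12 | isogmelinol, (1S,2R,5R,6S)-2,6-bis(3,4-dimethoxyphenyl)-3,7-dioxabicyclo[3.3.0]octan-1-ol | COc1ccc([C@H]2OC[C@]3(O)[C@@H](c4ccc(OC)c(OC)c4)OC[C@H]23)cc1OC | target

**Step count and risks**
Total step count: 5. Longest linear sequence: 5 steps (1 → 3 → 6 → 7 → 8 → 12).

Steps most likely to fail:

1. Step 5. Veratrole may capture the C6 benzylic cation, or the substrate's own aryl rings may act as nucleophiles and oligomerise, under the acidity needed to arylate C2. The fallback sets out from 7 and moves the bond formation to an aryl-metal addition. Camphorsulfonic acid in CH2Cl2 closes ring B first to give the bicyclic hydroxy lactone F1. DIBAL-H at −78 °C then gives bicyclic lactol 10, now isolated. Excess 3,4-dimethoxyphenylmagnesium bromide in THF adds to its open hydroxy-aldehyde form to give the triol F2 as a mixture of carbinol epimers. Acid-mediated cyclodehydration (camphorsulfonic acid, CH2Cl2) through the C2 benzylic cation closes ring A to the exo isomer. The fallback comes back to the route at 12.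

2. Step 2. Enantio- or diastereocontrol may be poor with the ring-constrained, γ-substituted allyl donor. The fallback sets out from 3 and 4. A zinc-mediated Barbier allylation (Zn dust, THF–sat. aq NH4Cl) gives the racemic alcohol, that is 6 together with its enantiomer F3. Preparative chromatography on a chiral stationary phase separates them. The fallback comes back to the route at 6.

3. Step 4. The unprotected triol may be over-reduced to the open pentaol, or may stall as aggregated aluminium alkoxides. The fallback sets out from 6 and reduces before oxidising. DIBAL-H (2.2 equiv, CH2Cl2, −78 °C) converts 6, which has a single free hydroxyl, into the α-methylene lactol F4. Catalytic OsO4/NMO dihydroxylation of F4, again anti to the C5 substituent, then gives the tetraol. The fallback comes back to the route at 8.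

**Further compounds**
F1 | step 5 | (1S,5R,6S)-6-(3,4-dimethoxyphenyl)-1-hydroxy-3,7-dioxabicyclo[3.3.0]octan-2-one | COc1ccc([C@H]2OC[C@]3(O)C(=O)OC[C@H]23)cc1OC
F2 | step 5 | (3S,4R,5S)-5-(3,4-dimethoxyphenyl)-3-[(3,4-dimethoxyphenyl)(hydroxy)methyl]-4-(hydroxymethyl)tetrahydrofuran-3-ol (carbinol epimers) | COc1ccc([C@H]2OC[C@](O)(C(O)c3ccc(OC)c(OC)c3)[C@@H]2CO)cc1OC
F3 | step 2 | (S)-4-[(R)-(3,4-dimethoxyphenyl)(hydroxy)methyl]-3-methylenedihydrofuran-2(3H)-one | C=C1C(=O)OC[C@H]1[C@@H](O)c1ccc(OC)c(OC)c1
F4 | step 4 | (4R)-4-[(S)-(3,4-dimethoxyphenyl)(hydroxy)methyl]-3-methylenetetrahydrofuran-2-ol (both C2 anomers) | C=C1C(O)OC[C@@H]1[C@H](O)c1ccc(OC)c(OC)c1
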